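**Retrosynthetic overview**
- Key disconnection: the C(=O)–Cα bond of the enone. The aryl aldehyde is used as an acyl anion equivalent (chelated acyl–rhodium hydride) and added with H across the terminal alkyne 4‑ethynylphenol. This alkyne hydroacylation forms the whole enone and fixes the E geometry in one step.
- The aldehyde partner comes from double nuclear C‑prenylation of 2,4‑dihydroxybenzaldehyde with prenyl bromide.
- No ring is formed; both benzene rings are bought intact.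

Assumption: the target has no stereocentre (it is achiral), so the only stereochemical element to control is the (E)‑enone double bond.

**Step 1**
Reactants: 1 2,4‑dihydroxybenzaldehyde; 2 prenyl bromide (1‑bromo‑3‑methylbut‑2‑ene)
Product: 5 2,4‑dihydroxy‑3,5‑bis(3‑methylbut‑2‑en‑1‑yl)benzaldehyde, via 3‑prenyl‑2,4‑dihydroxybenzaldehyde 3 (not isolated), via 5‑prenyl‑2,4‑dihydroxybenzaldehyde 4 (not isolated)
Conditions: 2 (2.3 equiv), 10% aq KOH (4 equiv), 0 °C → rt, 16 h; then 1 M HCl to pH 4, EtOAc, SiO2 (expect ca. 20–30%)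
Reagents that add atoms: prenyl bromide, CC(C)=CCBr
Why: Phenoxide C‑alkylation (nuclear prenylation): in water the solvated dianion of 1 reacts as a carbon nucleophile at C3 and C5 (both ortho to the 4‑oxide), SN2 at the primary allylic bromide keeps the linear prenyl group, and both mono‑prenyl isomers 3 and 4 converge on 5; no stereocentre is formed.

**Step 2**
Reactants: 5 2,4‑dihydroxy‑3,5‑bis(3‑methylbut‑2‑en‑1‑yl)benzaldehyde; 6 4‑ethynylphenol
Product: 7 (E)‑1‑[2,4‑dihydroxy‑3,5‑bis(3‑methylbut‑2‑en‑1‑yl)phenyl]‑3‑(4‑hydroxyphenyl)prop‑2‑en‑1‑one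
Conditions: [Rh(cod)Cl]2 (2.5 mol%), dppf (5 mol%), Na2CO3 (10 mol%), degassed toluene/1,4‑dioxane 4:1, 90 °C, 6 (1.5 equiv) added over 2 h, N2; dilute AcOH work‑up, SiO2
Reagents that add atoms: 4‑ethynylphenol, C#Cc1ccc(O)cc1
Why: Chelation‑assisted Rh(I)‑catalysed alkyne hydroacylation: the 2‑phenoxide binds Rh and oxidative addition of the formyl C–H gives a catalyst‑bound five‑membered acyl(hydrido)rhodium chelate, so the normally electrophilic CHO carbon is delivered as an acyl anion equivalent to the Rh‑activated alkyne; syn addition with Rh at the unhindered alkyne terminus and C–C reductive elimination give the linear (E)‑enone, every atom of 5 and 6 ends up in 7, and no stereocentre is formed.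

**Compound list**
1 | 2,4‑dihydroxybenzaldehyde | O=Cc1ccc(O)cc1O | starting material
2 | prenyl bromide (1‑bromo‑3‑methylbut‑2‑ene) | CC(C)=CCBr | starting material
3 | 2,4‑dihydroxy‑3‑(3‑methylbut‑2‑en‑1‑yl)benzaldehyde | CC(C)=CCc1c(O)ccc(C=O)c1O | intermediate
4 | 2,4‑dihydroxy‑5‑(3‑methylbut‑2‑en‑1‑yl)benzaldehyde | CC(C)=CCc1cc(C=O)c(O)cc1O | intermediate
5 | 2,4‑dihydroxy‑3,5‑bis(3‑methylbut‑2‑en‑1‑yl)benzaldehyde | CC(C)=CCc1cc(C=O)c(O)c(CC=C(C)C)c1O | intermediate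
6 | 4‑ethynylphenol | C#Cc1ccc(O)cc1 | starting material
7 | (E)‑1‑[2,4‑dihydroxy‑3,5‑bis(3‑methylbut‑2‑en‑1‑yl)phenyl]‑3‑(4‑hydroxyphenyl)prop‑2‑en‑1‑one | CC(C)=CCc1cc(C(=O)/C=C/c2ccc(O)cc2)c(O)c(CC=C(C)C)c1O | target

**Total step count:** 2
**Longest linear sequence:** 2

**Steps most likely to fail** (the route has only two steps, so step 2 is listed twice for its two independent failure modes)

1. Step 2, regiochemistry and turnover. The hydroacylation may give the branched 2‑aryl enone, stall on the hindered, electron‑rich aldehyde, or run on to the flavanone by oxa‑Michael closure. The fallback keeps the aldehyde carbon as the nucleophile but uses a classical dithiane acyl anion; it sets out from 5 and comes back at 7. Aldehyde 5 is capped (NaH, MOMCl, DMF, 0 °C → rt) to give 2,4‑bis(methoxymethoxy)‑3,5‑bis(3‑methylbut‑2‑en‑1‑yl)benzaldehyde F1. This is converted with 1,3‑propanedithiol and catalytic LiBF4 (MeCN, rt, MOM ethers retained) into 2‑[2,4‑bis(methoxymethoxy)‑3,5‑bis(3‑methylbut‑2‑en‑1‑yl)phenyl]‑1,3‑dithiane F2. Separately, commercial 4‑(methoxymethoxy)benzaldehyde is methylenated (Me3S+ I−, NaH, DMSO/THF) to racemic 2‑[4‑(methoxymethoxy)phenyl]oxirane F3, used crude. Lithiated F2 (n‑BuLi, THF, −40 °C) opens F3 at the CH2 terminus to give 2‑{2‑[2,4‑bis(methoxymethoxy)‑3,5‑bis(3‑methylbut‑2‑en‑1‑yl)phenyl]‑1,3‑dithian‑2‑yl}‑1‑[4‑(methoxymethoxy)phenyl]ethan‑1‑ol F4. MeI/CaCO3 in MeCN/H2O (45 °C) unmasks the ketone to 1‑[2,4‑bis(methoxymethoxy)‑3,5‑bis(3‑methylbut‑2‑en‑1‑yl)phenyl]‑3‑hydroxy‑3‑[4‑(methoxymethoxy)phenyl]propan‑1‑one F5. Brief 3 M HCl/MeOH (50 °C) removes the three MOM groups and dehydrates the benzylic alcohol to the (E)‑enone 7; the carbinol stereocentre is racemic and is destroyed here.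

2. Step 1, double C‑prenylation. It may give mainly mono‑prenyl and O‑prenyl products in an inseparable mixture. The fallback fixes both positions by halogenation and cross‑coupling; it sets out from 1 and comes back at 5. Aldehyde 1 is iodinated twice (ICl 2.2 equiv, AcOH, rt; positions 3 and 5, ortho to the 4‑OH) to 2,4‑dihydroxy‑3,5‑diiodobenzaldehyde F6. Both C–I bonds are then prenylated in one Stille coupling with tributyl(3‑methylbut‑2‑en‑1‑yl)stannane (2.6 equiv, Pd(PPh3)4 5 mol%, DMF, 90 °C; α‑coupling keeps the linear prenyl group) to give 5.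

3. Step 2, the alkyne partner. Free 4‑ethynylphenol may oligomerise at 90 °C or tie up rhodium as a non‑chelating phenoxide. The fallback masks its phenol; it sets out from 6 (with 5) and comes back at 7. Alkyne 6 is silylated on arrival (TBSCl, imidazole, DMF, rt) to tert‑butyl(4‑ethynylphenoxy)dimethylsilane F7. F7 is coupled with 5 under the step 2 conditions to (E)‑3‑{4‑[(tert‑butyldimethylsilyl)oxy]phenyl}‑1‑[2,4‑dihydroxy‑3,5‑bis(3‑methylbut‑2‑en‑1‑yl)phenyl]prop‑2‑en‑1‑one F8. TBAF buffered with AcOH (THF, 0 °C) then gives 7 without base‑induced flavanone closure.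

**Further compounds**
F1 | step 2 | 2,4‑bis(methoxymethoxy)‑3,5‑bis(3‑methylbut‑2‑en‑1‑yl)benzaldehyde | COCOc1c(CC=C(C)C)cc(C=O)c(OCOC)c1CC=C(C)C
F2 | step 2 | 2‑[2,4‑bis(methoxymethoxy)‑3,5‑bis(3‑methylbut‑2‑en‑1‑yl)phenyl]‑1,3‑dithiane | COCOc1c(CC=C(C)C)cc(C2SCCCS2)c(OCOC)c1CC=C(C)C
F3 | step 2 | 2‑[4‑(methoxymethoxy)phenyl]oxirane (racemic) | COCOc1ccc(C2CO2)cc1
F4 | step 2 | 2‑{2‑[2,4‑bis(methoxymethoxy)‑3,5‑bis(3‑methylbut‑2‑en‑1‑yl)phenyl]‑1,3‑dithian‑2‑yl}‑1‑[4‑(methoxymethoxy)phenyl]ethan‑1‑ol (racemic) | COCOc1ccc(C(O)CC2(SCCCS2)c2cc(CC=C(C)C)c(OCOC)c(CC=C(C)C)c2OCOC)cc1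
F5 | step 2 | 1‑[2,4‑bis(methoxymethoxy)‑3,5‑bis(3‑methylbut‑2‑en‑1‑yl)phenyl]‑3‑hydroxy‑3‑[4‑(methoxymethoxy)phenyl]propan‑1‑one (racemic) | COCOc1ccc(C(O)CC(=O)c2cc(CC=C(C)C)c(OCOC)c(CC=C(C)C)c2OCOC)cc1
F6 | step 1 | 2,4‑dihydroxy‑3,5‑diiodobenzaldehyde | O=Cc1cc(I)c(O)c(I)c1O
F7 | step 2 | tert‑butyl(4‑ethynylphenoxy)dimethylsilane | C#Cc1ccc(O[Si](C)(C)C(C)(C)C)cc1
F8 | step 2 | (E)‑3‑{4‑[(tert‑butyldimethylsilyl)oxy]phenyl}‑1‑[2,4‑dihydroxy‑3,5‑bis(3‑methylbut‑2‑en‑1‑yl)phenyl]prop‑2‑en‑1‑one | CC(C)=CCc1cc(C(=O)/C=C/c2ccc(O[Si](C)(C)C(C)(C)C)cc2)c(O)c(CC=C(C)C)c1O
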